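Retrosynthesis: after the six masked O–H groups, the C1–C(=O) bond of the butyryl group on ring C is cut, then ring C itself at C2–C3 and C4–C5. This separates a ring B cyclobutenone (supplying C5, C6, C1, C2) from a ring A silyl ynol ether (supplying C3, C4).
The cyclobutenone goes back to a ring B silyl ynol ether and ketene. Each ynol ether is cut at its alkyne C–O bond and at the ring–CH2 bond (propargyl arm), and each filicinic ring at its two C–CH3 bonds to an acylphloroglucinol.
Enabling feature: ring C alternates oxygen (C2, C4, C6) with carbon substituents (C1 butyryl, C3 CH2–ring A, C5 CH2–ring B). A 3-silyloxy vinylketene and a silyl ynol ether give exactly this pattern, so each methylene bridge travels on a different partner.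
Forward order: rings A and B first (dearomative gem-dimethylation), each then given a propargyl arm that supplies its bridge carbon and two ring C carbons. The four-membered ring is built on the ring B arm, ring C closes last (step 10), and butyrylation at C1 and deprotection finish.
Stereochemistry: the target has no stereocentre and no stereogenic double bond, so only regiochemistry is controlled; the one transient stereocentre of the key step is erased in the same flask.

Key step: step 10

Assumption: the filicinic rings are drawn in the tautomer of the target SMILES, and exhaustive O-methylation is taken to give the 3,5-dimethoxy isomer shown; other enol ether regioisomers would be carried through in the same way, since all four methyl groups are hydrolysed in step 13.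
Shorthand in names: ring-A-yl = 5-acetyl-2,6-dimethoxy-3,3-dimethyl-4-oxocyclohexa-1,5-dien-1-yl; ring-B-yl = 2,6-dimethoxy-3,3-dimethyl-4-oxo-5-propanoylcyclohexa-1,5-dien-1-yl.

Step 1
Reactants: 1 1-(2,4,6-trihydroxyphenyl)ethanone; 2 iodomethane
Product: 3 2-acetyl-3,5-dihydroxy-6,6-dimethylcyclohexa-2,4-dien-1-one (acetylfilicinic acid)
Conditions: MeI (2.2 equiv), NaOMe (3 equiv), MeOH, 0 °C → rt
Reagents that add atoms: iodomethane, CI
Why: Dearomative double C-methylation of an acylphloroglucinol anion is a known entry to acylfilicinic acids, the second methyl group entering at the carbon already methylated to leave a stabilised vinylogous acid anion that resists further alkylation under controlled stoichiometry.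

Step 2
Reactants: 3 acetylfilicinic acid; 4 3-bromoprop-1-yne (propargyl bromide)
Product: 5 2-acetyl-3,5-dihydroxy-6,6-dimethyl-4-(prop-2-yn-1-yl)cyclohexa-2,4-dien-1-one
Conditions: propargyl bromide (1.05 equiv), NaOMe (2.1 equiv), MeOH, 0 °C → rt
Reagents that add atoms: 3-bromoprop-1-yne, C#CCBr
Why: C-alkylation of a cyclic triketone enolate in a protic medium should take place at the one unsubstituted ring carbon between the two enolate oxygens, as in the known C-allylations of acylfilicinic acids, and one equivalent of bromide should hold it at the mono-alkyl stage.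

Step 3
Reactants: 5 2-acetyl-3,5-dihydroxy-6,6-dimethyl-4-(prop-2-yn-1-yl)cyclohexa-2,4-dien-1-one
Product: 6 2-acetyl-3,5-dimethoxy-6,6-dimethyl-4-(prop-2-yn-1-yl)cyclohexa-2,4-dien-1-one
Conditions: Me3SiCHN2 (excess), MeOH–toluene, 0 °C → rt
Reagents that add atoms: (trimethylsilyl)diazomethane, C[Si](C)(C)C=[N+]=[N-]
Why: O-methylation of vinylogous acids with a diazoalkane should convert both acidic enols into methyl enol ethers without the C-methylation of the fully substituted ring carbon that a methyl halide and base would cause.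

Step 4
Reactants: 6 2-acetyl-3,5-dimethoxy-6,6-dimethyl-4-(prop-2-yn-1-yl)cyclohexa-2,4-dien-1-one
Product: 8 2-acetyl-3,5-dimethoxy-6,6-dimethyl-4-[3-(triisopropylsilyloxy)prop-2-yn-1-yl]cyclohexa-2,4-dien-1-one (fragment 1), via dilithium ynolate enolate 7 (not isolated)
Conditions: LiN(SiMe3)2 (3.2 equiv), tBuOOH (1.05 equiv), THF, −78 → 0 °C; iPr3SiCl (1.2 equiv), −78 → 0 °C; pH 7 buffer
Reagents that add atoms: tert-butyl hydroperoxide, CC(C)(C)OO; chlorotriisopropylsilane, CC(C)[Si](Cl)(C(C)C)C(C)C
Why: Oxidation of a lithium acetylide (RC≡CLi) by LiOOtBu to the lithium ynolate (RC≡COLi) and O-silylation with a bulky chlorosilane is the standard route to triisopropylsilyl ynol ethers, and here the acetyl group is carried through as its lithium enolate (C(OLi)=CH2), which shields the ketone from acetylide and ynolate, should not be silylated by iPr3SiCl and returns as the ketone on work-up.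

Step 5
Reactants: 9 1-(2,4,6-trihydroxyphenyl)propan-1-one; 2 iodomethane
Product: 10 3,5-dihydroxy-6,6-dimethyl-2-propanoylcyclohexa-2,4-dien-1-one (propionylfilicinic acid)
Conditions: MeI (2.2 equiv), NaOMe (3 equiv), MeOH, 0 °C → rt
Reagents that add atoms: iodomethane, CI
Why: The same dearomative geminal C-methylation of an acylphloroglucinol anion as in step 1 should give the propionyl member of the filicinic acid series.

Step 6
Reactants: 10 propionylfilicinic acid; 4 3-bromoprop-1-yne (propargyl bromide)
Product: 11 3,5-dihydroxy-6,6-dimethyl-2-propanoyl-4-(prop-2-yn-1-yl)cyclohexa-2,4-dien-1-one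
Conditions: propargyl bromide (1.05 equiv), NaOMe (2.1 equiv), MeOH, 0 °C → rt
Reagents that add atoms: 3-bromoprop-1-yne, C#CCBr
Why: C-alkylation of the triketone enolate at its only unsubstituted ring carbon should proceed as in step 2.

Step 7
Reactants: 11 3,5-dihydroxy-6,6-dimethyl-2-propanoyl-4-(prop-2-yn-1-yl)cyclohexa-2,4-dien-1-one
Product: 12 3,5-dimethoxy-6,6-dimethyl-2-propanoyl-4-(prop-2-yn-1-yl)cyclohexa-2,4-dien-1-one
Conditions: Me3SiCHN2 (excess), MeOH–toluene, 0 °C → rt
Reagents that add atoms: (trimethylsilyl)diazomethane, C[Si](C)(C)C=[N+]=[N-]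
Why: Diazoalkane O-methylation of both vinylogous acid hydroxyls should proceed as in step 3.

Step 8
Reactants: 12 3,5-dimethoxy-6,6-dimethyl-2-propanoyl-4-(prop-2-yn-1-yl)cyclohexa-2,4-dien-1-one
Product: 14 3,5-dimethoxy-6,6-dimethyl-2-propanoyl-4-[3-(triisopropylsilyloxy)prop-2-yn-1-yl]cyclohexa-2,4-dien-1-one, via dilithium ynolate enolate 13 (not isolated)
Conditions: LiN(SiMe3)2 (3.2 equiv), tBuOOH (1.05 equiv), THF, −78 → 0 °C; iPr3SiCl (1.2 equiv), −78 → 0 °C; pH 7 buffer
Reagents that add atoms: tert-butyl hydroperoxide, CC(C)(C)OO; chlorotriisopropylsilane, CC(C)[Si](Cl)(C(C)C)C(C)C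
Why: Acetylide oxidation with LiOOtBu and O-silylation of the ynolate should proceed as in step 4, the propionyl group being masked in the flask as its more hindered lithium enolate, which is protonated on work-up.

Step 9
Reactants: 14 3,5-dimethoxy-6,6-dimethyl-2-propanoyl-4-[3-(triisopropylsilyloxy)prop-2-yn-1-yl]cyclohexa-2,4-dien-1-one; 15 ketene (gas, generated immediately before use by pyrolysis of acetone)
Product: 16 2-[(ring-B-yl)methyl]-3-(triisopropylsilyloxy)cyclobut-2-en-1-one (fragment 2)
Conditions: ketene (gas, excess), CH2Cl2, 0 °C → rt; volatiles removed, rapid filtration through Et3N-deactivated silica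
Reagents that add atoms: ketene, C=C=O
Why: The thermal (2+2) cycloaddition of ketene with a silyl ynol ether is a known route to 3-silyloxycyclobutenones, the alkyne carbon remote from oxygen bonding to the ketene carbonyl carbon and the oxygen-bearing carbon to the ketene CH2, which places the ring B arm at C2 and the silyloxy group at C3.

Step 10
Reactants: 16 2-[(ring-B-yl)methyl]-3-(triisopropylsilyloxy)cyclobut-2-en-1-one (fragment 2); 8 2-acetyl-3,5-dimethoxy-6,6-dimethyl-4-[3-(triisopropylsilyloxy)prop-2-yn-1-yl]cyclohexa-2,4-dien-1-one (fragment 1)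
Product: 21 2-[(ring-A-yl)methyl]-4-[(ring-B-yl)methyl]-3,5-bis(triisopropylsilyloxy)phenol, via vinylketene 17 (not isolated), via vinylcyclobutenone 18 (not isolated), via dienylketene 19 (not isolated), via cyclohexadienone 20 (not isolated)
Conditions: 8 (1.2 equiv), toluene (degassed), sealed tube, 80 °C then 110 °C
Reagents that add atoms: none
Why: Proposed new method: Heating should open cyclobutenone 16 by 4π electrocyclic cleavage of its C1–C4 bond to the 3-silyloxy vinylketene 17; the carbon of ynol ether 8 remote from oxygen then attacks the ketene carbonyl carbon and the oxygen-bearing carbon bonds to the ketene α-carbon in a (2+2) cycloaddition to vinylcyclobutenone 18, which opens again to dienylketene 19 and closes ring C by a thermally allowed disrotatory 6π electrocyclisation (ketene carbon onto the terminal CH2) to cyclohexadienone 20, whose tautomerisation to phenol 21 is irreversible. The closest known reaction is the Danheiser benzannulation of cyclobutenones with trialkylsilyl ynol ethers, which gives resorcinol monosilyl ethers; new here are the 3-silyloxy group on the cyclobutenone, which turns the product into a phloroglucinol with three differentiated oxygens, and the size of both partners. No stereocentre results, because the quaternary carbon of 18 is formed racemic and becomes trigonal again in 19. The step needs regiocontrol in the (2+2) event, and polarity alone should secure it: the ketene is electrophilic only at its carbonyl carbon and the ynol ether nucleophilic only at its β-carbon, so the ring A arm ends at C3 between the new hydroxyl (C2) and the alkyne-derived oxygen (C4), the ring B arm at C5, and the cyclobutenone CH2 becomes the unsubstituted C1. The dienones, acyl ketones and methyl enol ethers of rings A and B should be spectators under neutral thermal conditions, and the temperature is kept below that at which silyl ynol ethers rearrange to silylketenes.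

Step 11
Reactants: 21 2-[(ring-A-yl)methyl]-4-[(ring-B-yl)methyl]-3,5-bis(triisopropylsilyloxy)phenol; 22 butanoyl chloride
Product: 23 1-{2-hydroxy-3-[(ring-A-yl)methyl]-5-[(ring-B-yl)methyl]-4,6-bis(triisopropylsilyloxy)phenyl}butan-1-one
Conditions: PrCOCl (1.5 equiv), TiCl4 (4 equiv), CH2Cl2, −78 → −20 °C
Reagents that add atoms: butanoyl chloride, CCCC(=O)Cl
Why: Friedel–Crafts acylation directed by the aryloxytitanium trichloride (ArOTiCl3) of the free C2 hydroxyl should occur at C1, the only unsubstituted carbon of ring C and one activated by three oxygen substituents, either directly or through the aryl ester and its Fries shift, at a temperature where aryl silyl ethers and vinylogous methyl esters are expected to persist.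

Step 12
Reactants: 23 1-{2-hydroxy-3-[(ring-A-yl)methyl]-5-[(ring-B-yl)methyl]-4,6-bis(triisopropylsilyloxy)phenyl}butan-1-one
Product: 24 1-{2,4,6-trihydroxy-3-[(ring-A-yl)methyl]-5-[(ring-B-yl)methyl]phenyl}butan-1-one
Conditions: Bu4NF (2.5 equiv), AcOH (2.5 equiv), THF, 0 °C
Reagents that add atoms: none
Why: Fluoride cleavage of the two aryl triisopropylsilyl ethers, buffered with acetic acid, should free the phloroglucinol without exposing it to base, under which methylene-bridged phloroglucinols can exchange their bridges.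

Step 13
Reactants: 24 1-{2,4,6-trihydroxy-3-[(ring-A-yl)methyl]-5-[(ring-B-yl)methyl]phenyl}butan-1-one
Product: 25 1-{3-[(5-acetyl-2,6-dihydroxy-3,3-dimethyl-4-oxocyclohexa-1,5-dien-1-yl)methyl]-5-[(2,6-dihydroxy-3,3-dimethyl-4-oxo-5-propanoylcyclohexa-1,5-dien-1-yl)methyl]-2,4,6-trihydroxyphenyl}butan-1-one (CNP0325527.0)
Conditions: 2 M aq. HCl–THF, 40 °C
Reagents that add atoms: water, O
Why: Acid hydrolysis of the four vinylogous methyl esters (conjugate addition of water to the protonated β-methoxyenone, then loss of methanol) should release the enols of rings A and B and give the target in its hydrogen-bonded tautomer.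

Compound list
1 | 1-(2,4,6-trihydroxyphenyl)ethanone | CC(=O)c1c(O)cc(O)cc1O | starting material
2 | iodomethane | CI | starting material
3 | 2-acetyl-3,5-dihydroxy-6,6-dimethylcyclohexa-2,4-dien-1-one (acetylfilicinic acid) | CC(=O)C1=C(O)C=C(O)C(C)(C)C1=O | intermediate
4 | 3-bromoprop-1-yne (propargyl bromide) | C#CCBr | starting material
5 | 2-acetyl-3,5-dihydroxy-6,6-dimethyl-4-(prop-2-yn-1-yl)cyclohexa-2,4-dien-1-one | C#CCC1=C(O)C(C)(C)C(=O)C(C(C)=O)=C1O | intermediate
6 | 2-acetyl-3,5-dimethoxy-6,6-dimethyl-4-(prop-2-yn-1-yl)cyclohexa-2,4-dien-1-one | C#CCC1=C(OC)C(C)(C)C(=O)C(C(C)=O)=C1OC | intermediate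
7 | dilithium salt of 6 oxidised at the alkyne terminus (ynolate) and deprotonated at the acetyl group (enolate) | [Li+].[Li+].[O-]C#CCC1=C(OC)C(C)(C)C(=O)C(C(=C)[O-])=C1OC | intermediate (not isolated)
8 | 2-acetyl-3,5-dimethoxy-6,6-dimethyl-4-[3-(triisopropylsilyloxy)prop-2-yn-1-yl]cyclohexa-2,4-dien-1-one (fragment 1) | CC(C)[Si](C(C)C)(C(C)C)OC#CCC1=C(OC)C(C)(C)C(=O)C(C(C)=O)=C1OC | intermediate
9 | 1-(2,4,6-trihydroxyphenyl)propan-1-one | CCC(=O)c1c(O)cc(O)cc1O | starting material
10 | 3,5-dihydroxy-6,6-dimethyl-2-propanoylcyclohexa-2,4-dien-1-one (propionylfilicinic acid) | CCC(=O)C1=C(O)C=C(O)C(C)(C)C1=O | intermediate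
11 | 3,5-dihydroxy-6,6-dimethyl-2-propanoyl-4-(prop-2-yn-1-yl)cyclohexa-2,4-dien-1-one | C#CCC1=C(O)C(C)(C)C(=O)C(C(=O)CC)=C1O | intermediate
12 | 3,5-dimethoxy-6,6-dimethyl-2-propanoyl-4-(prop-2-yn-1-yl)cyclohexa-2,4-dien-1-one | C#CCC1=C(OC)C(C)(C)C(=O)C(C(=O)CC)=C1OC | intermediate
13 | dilithium salt of 12 oxidised at the alkyne terminus (ynolate) and deprotonated at the propanoyl group (Z enolate drawn, geometry immaterial) | [Li+].[Li+].[O-]C#CCC1=C(OC)C(C)(C)C(=O)C(C(/[O-])=C/C)=C1OC | intermediate (not isolated)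
14 | 3,5-dimethoxy-6,6-dimethyl-2-propanoyl-4-[3-(triisopropylsilyloxy)prop-2-yn-1-yl]cyclohexa-2,4-dien-1-one | CC(C)[Si](C(C)C)(C(C)C)OC#CCC1=C(OC)C(C)(C)C(=O)C(C(=O)CC)=C1OC | intermediate
15 | ketene (ethenone) | C=C=O | starting material (generated from commercial acetone by pyrolysis directly before use)
16 | 2-[(ring-B-yl)methyl]-3-(triisopropylsilyloxy)cyclobut-2-en-1-one (fragment 2) | CC(C)[Si](C(C)C)(C(C)C)OC1=C(CC2=C(OC)C(C)(C)C(=O)C(C(=O)CC)=C2OC)C(=O)C1 | intermediate
17 | 2-[(ring-B-yl)methyl]-3-(triisopropylsilyloxy)buta-1,3-dien-1-one (vinylketene) | C=C(O[Si](C(C)C)(C(C)C)C(C)C)C(CC2=C(OC)C(C)(C)C(=O)C(C(=O)CC)=C2OC)=C=O | intermediate (not isolated)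
18 | 2-[(ring-A-yl)methyl]-4-[(ring-B-yl)methyl]-3-(triisopropylsilyloxy)-4-[1-(triisopropylsilyloxy)ethenyl]cyclobut-2-en-1-one (racemic) | O=C1C(CC2=C(OC)C(C)(C)C(=O)C(C(C)=O)=C2OC)=C(O[Si](C(C)C)(C(C)C)C(C)C)C1(CC3=C(OC)C(C)(C)C(=O)C(C(=O)CC)=C3OC)C(=C)O[Si](C(C)C)(C(C)C)C(C)C | intermediate (not isolated)
19 | 2-[(ring-A-yl)methyl]-4-[(ring-B-yl)methyl]-3,5-bis(triisopropylsilyloxy)hexa-1,3,5-trien-1-one, ketene and vinyl groups cis on the central double bond (dienylketene) | O=C=C(CC2=C(OC)C(C)(C)C(=O)C(C(C)=O)=C2OC)/C(O[Si](C(C)C)(C(C)C)C(C)C)=C(CC3=C(OC)C(C)(C)C(=O)C(C(=O)CC)=C3OC)\C(=C)O[Si](C(C)C)(C(C)C)C(C)C | intermediate (not isolated)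
20 | 2-[(ring-A-yl)methyl]-4-[(ring-B-yl)methyl]-3,5-bis(triisopropylsilyloxy)cyclohexa-2,4-dien-1-one | O=C1CC(O[Si](C(C)C)(C(C)C)C(C)C)=C(CC3=C(OC)C(C)(C)C(=O)C(C(=O)CC)=C3OC)C(O[Si](C(C)C)(C(C)C)C(C)C)=C1CC2=C(OC)C(C)(C)C(=O)C(C(C)=O)=C2OC | intermediate (not isolated)
21 | 2-[(ring-A-yl)methyl]-4-[(ring-B-yl)methyl]-3,5-bis(triisopropylsilyloxy)phenol (ring C with C2–OH free, C4 and C6 silylated, C1–H) | CC(C)[Si](C(C)C)(C(C)C)Oc1cc(O)c(CC2=C(OC)C(C)(C)C(=O)C(C(C)=O)=C2OC)c(O[Si](C(C)C)(C(C)C)C(C)C)c1CC3=C(OC)C(C)(C)C(=O)C(C(=O)CC)=C3OC | intermediate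
22 | butanoyl chloride | CCCC(=O)Cl | starting material
23 | 1-{2-hydroxy-3-[(ring-A-yl)methyl]-5-[(ring-B-yl)methyl]-4,6-bis(triisopropylsilyloxy)phenyl}butan-1-one | CCCC(=O)c1c(O)c(CC2=C(OC)C(C)(C)C(=O)C(C(C)=O)=C2OC)c(O[Si](C(C)C)(C(C)C)C(C)C)c(CC3=C(OC)C(C)(C)C(=O)C(C(=O)CC)=C3OC)c1O[Si](C(C)C)(C(C)C)C(C)C | intermediate
24 | 1-{2,4,6-trihydroxy-3-[(ring-A-yl)methyl]-5-[(ring-B-yl)methyl]phenyl}butan-1-one | CCCC(=O)c1c(O)c(CC2=C(OC)C(C)(C)C(=O)C(C(C)=O)=C2OC)c(O)c(CC3=C(OC)C(C)(C)C(=O)C(C(=O)CC)=C3OC)c1O | intermediate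
25 | 1-{3-[(5-acetyl-2,6-dihydroxy-3,3-dimethyl-4-oxocyclohexa-1,5-dien-1-yl)methyl]-5-[(2,6-dihydroxy-3,3-dimethyl-4-oxo-5-propanoylcyclohexa-1,5-dien-1-yl)methyl]-2,4,6-trihydroxyphenyl}butan-1-one (CNP0325527.0) | CCCC(=O)c1c(O)c(CC2=C(O)C(C)(C)C(=O)C(C(C)=O)=C2O)c(O)c(CC2=C(O)C(C)(C)C(=O)C(C(=O)CC)=C2O)c1O | target

Total step count: 13 (steps 1–4 for fragment 1, steps 5–9 for fragment 2, steps 10–13 after their union).
Longest linear sequence: 9 steps (steps 5–13, from 9).

Steps most likely to fail

Step 10 (proposed new method). The push–pull cyclobutenone may resist 4π opening at temperatures the ynol ether survives. The ynol ether may isomerise by 1,3-silyl shift to a silylketene. The vinylketene may also be lost to dimerisation or to acylation of the product phenol. The fallback gives up the benzannulation and builds ring C from a preformed phloroglucinol by aminomethyl (Mannich) bridging, known chemistry for methylene-bridged acylphloroglucinols. It sets out from 3 and 10 and returns to the route at 25. Compound 3 with aqueous CH2O and Me2NH should give the Mannich base 2-acetyl-4-[(dimethylamino)methyl]-3,5-dihydroxy-6,6-dimethylcyclohexa-2,4-dien-1-one F1. Warming F1 in dioxane with an excess of commercial 1-(2,4,6-trihydroxyphenyl)butan-1-one F2 should expel dimethylamine and C-alkylate the phloroglucinol, giving the ring A–CH2–ring C dimer 1-{3-[(5-acetyl-2,6-dihydroxy-3,3-dimethyl-4-oxocyclohexa-1,5-dien-1-yl)methyl]-2,4,6-trihydroxyphenyl}butan-1-one F3. The Mannich base made in the same way from 10, 4-[(dimethylamino)methyl]-3,5-dihydroxy-6,6-dimethyl-2-propanoylcyclohexa-2,4-dien-1-one F4, would then alkylate the last free ring carbon of F3 and give 25.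

Step 4. Two anionic sites must be told apart in one flask: silylation of the acetyl enolate, its aldol-type self-condensation or its oxidation at carbon would erode the chemoselectivity. The propionyl enolate of step 8 is more hindered and is judged less exposed. The fallback takes the ketone out of play before the oxidation instead of in the flask; it sets out from 6 and returns at 8. Soft enolisation of 6 (Et3SiOTf, Et3N, CH2Cl2, 0 °C) should give the triethylsilyl enol ether 3,5-dimethoxy-6,6-dimethyl-4-(prop-2-yn-1-yl)-2-[1-(triethylsilyloxy)ethenyl]cyclohexa-2,4-dien-1-one F5, which has no acidic C–H other than the alkyne. Acetylide oxidation with LiOOtBu and trapping with iPr3SiCl (two equivalents of LiN(SiMe3)2 in all) would give the doubly silylated 3,5-dimethoxy-6,6-dimethyl-2-[1-(triethylsilyloxy)ethenyl]-4-[3-(triisopropylsilyloxy)prop-2-yn-1-yl]cyclohexa-2,4-dien-1-one F6. Methanolysis of the labile triethylsilyl dienol ether (K2CO3, MeOH, 0 °C), to which the hindered triisopropylsilyl ynol ether should be inert, would return 8.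

Step 11. Under TiCl4 the aryl silyl ethers or methyl enol ethers may be cleaved, the acylation may stop at the aryl ester, or ring C may be protonated at a bridge-bearing carbon and lose a bridge by retro-Friedel–Crafts cleavage. The fallback replaces the acyl chloride and Lewis acid by the Houben–Hoesch reaction, the classical acylation of free phloroglucinols; it sets out from 21 and returns at 25. Bu4NF–AcOH should convert 21 into the triol 2-[(ring-A-yl)methyl]-4-[(ring-B-yl)methyl]benzene-1,3,5-triol F7. Butanenitrile, ZnCl2 and dry HCl in Et2O at 0 °C should then give, at the only free ring carbon, the ketiminium chloride 1-{2,4,6-trihydroxy-3-[(ring-A-yl)methyl]-5-[(ring-B-yl)methyl]phenyl}butan-1-iminium chloride F8. Warming F8 in dilute aqueous HCl is expected to hydrolyse the iminium group and the four methyl enol ethers together and give 25.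

Further compounds
F1 | step 10 | 2-acetyl-4-[(dimethylamino)methyl]-3,5-dihydroxy-6,6-dimethylcyclohexa-2,4-dien-1-one | CN(C)CC1=C(O)C(C)(C)C(=O)C(C(C)=O)=C1O
F2 | step 10 | 1-(2,4,6-trihydroxyphenyl)butan-1-one (purchased) | CCCC(=O)c1c(O)cc(O)cc1O
F3 | step 10 | 1-{3-[(5-acetyl-2,6-dihydroxy-3,3-dimethyl-4-oxocyclohexa-1,5-dien-1-yl)methyl]-2,4,6-trihydroxyphenyl}butan-1-one | CCCC(=O)c1c(O)cc(O)c(CC2=C(O)C(C)(C)C(=O)C(C(C)=O)=C2O)c1O
F4 | step 10 | 4-[(dimethylamino)methyl]-3,5-dihydroxy-6,6-dimethyl-2-propanoylcyclohexa-2,4-dien-1-one | CN(C)CC1=C(O)C(C)(C)C(=O)C(C(=O)CC)=C1O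
F5 | step 4 | 3,5-dimethoxy-6,6-dimethyl-4-(prop-2-yn-1-yl)-2-[1-(triethylsilyloxy)ethenyl]cyclohexa-2,4-dien-1-one | C#CCC1=C(OC)C(C)(C)C(=O)C(C(=C)O[Si](CC)(CC)CC)=C1OC
F6 | step 4 | 3,5-dimethoxy-6,6-dimethyl-2-[1-(triethylsilyloxy)ethenyl]-4-[3-(triisopropylsilyloxy)prop-2-yn-1-yl]cyclohexa-2,4-dien-1-one | CC(C)[Si](C(C)C)(C(C)C)OC#CCC1=C(OC)C(C)(C)C(=O)C(C(=C)O[Si](CC)(CC)CC)=C1OC
F7 | step 11 | 2-[(ring-A-yl)methyl]-4-[(ring-B-yl)methyl]benzene-1,3,5-triol | Oc1cc(O)c(CC2=C(OC)C(C)(C)C(=O)C(C(C)=O)=C2OC)c(O)c1CC3=C(OC)C(C)(C)C(=O)C(C(=O)CC)=C3OC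
F8 | step 11 | 1-{2,4,6-trihydroxy-3-[(ring-A-yl)methyl]-5-[(ring-B-yl)methyl]phenyl}butan-1-iminium chloride | CCCC(=[NH2+])c1c(O)c(CC2=C(OC)C(C)(C)C(=O)C(C(C)=O)=C2OC)c(O)c(CC3=C(OC)C(C)(C)C(=O)C(C(=O)CC)=C3OC)c1O.[Cl-]
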